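The target is read as Br2 added to an acyclic epoxy diene. In chain numbering from C1 (CHBr) to C8 (CH2Cl), the oxolane oxygen bridges C3 and C6, and each of these carbons has a brominated neighbour (C4 in the ring, C7 outside it). One operation therefore suffices: Br+ adds to C4 of an E C3=C4 alkene, the oxygen of a C6–C7 oxirane closes onto C3, and bromide opens the resulting bicyclic oxonium ion at C7. This forms the oxolane and sets C3, C4 and C7 from the oxirane stereocentres. The precursor is a linear (1E,3E,6R,7S)-6,7-epoxy-1-bromo-8-chloro-3,7-dimethylocta-1,3-diene, assembled by alkenyl–allyl coupling and Sharpless epoxidation.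

Key step: step 11

Remark: chain numbering C1 (CHBr) to C8 (CH2Cl) is used throughout; the target SMILES is taken as drawn (3S,4R,6R,7R in this numbering), and compound 1 is assumed to be bought as the pure E isomer.

Step 1
Reactants: 1 (E)-3-methylpent-2-en-4-yn-1-ol
Product: 4 (E)-3-methyl-5-(trimethylsilyl)pent-2-en-4-yn-1-ol, via dilithio alkoxide acetylide 2 (not isolated), via bis-silyl ether 3 (not isolated)
Conditions: n-BuLi (2.1 equiv), THF, −78 °C; Me3SiCl (2.2 equiv), −78 °C to rt; then 1 M HCl, rt
Reagents that add atoms: chlorotrimethylsilane, C[Si](C)(C)Cl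
Why: Double deprotonation (O–H, then the alkyne C–H), silylation of both anions and acid hydrolysis of the labile O–Si bond is the standard acetylide C-silylation of a hydroxy alkyne and leaves the E alkene untouched.

Step 2
Reactants: 4 (E)-3-methyl-5-(trimethylsilyl)pent-2-en-4-yn-1-ol
Product: 5 [(E)-5-chloro-3-methylpent-3-en-1-yn-1-yl]trimethylsilane
Conditions: PPh3 (1.3 equiv), CCl4, 70 °C
Reagents that add atoms: carbon tetrachloride, ClC(Cl)(Cl)Cl
Why: In this Appel reaction chloride displaces the alkoxyphosphonium group at the primary allylic carbon under neutral conditions, so no allylic transposition is expected and the E geometry and the silylalkyne should survive.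

Step 3
Reactants: 6 prop-2-yn-1-ol
Product: 8 (E)-3-iodo-2-methylprop-2-en-1-ol, via alkenylalane 7 (not isolated)
Conditions: Me3Al (3 equiv), Cp2ZrCl2 (0.25 equiv), CH2Cl2, 0 °C to rt; then I2, THF, −30 to 0 °C; aq K2CO3
Reagents that add atoms: trimethylaluminium, C[Al](C)C; iodine, II
Why: In the Negishi zirconium-catalysed carboalumination, methyl and aluminium add syn across the alkyne with aluminium at the terminal carbon, and iodinolysis of the C–Al bond with retention should give the E iodide only.

Step 4
Reactants: 8 (E)-3-iodo-2-methylprop-2-en-1-ol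
Product: 9 tert-butyl{[(E)-3-iodo-2-methylprop-2-en-1-yl]oxy}dimethylsilane
Conditions: TBSCl, imidazole, CH2Cl2, 0 °C to rt
Reagents that add atoms: tert-butyldimethylsilyl chloride, CC(C)(C)[Si](C)(C)Cl
Why: Imidazole-promoted O-silylation of a primary alcohol masks the acidic hydroxyl before the halogen–metal exchange.

Step 5
Reactants: 9 tert-butyl{[(E)-3-iodo-2-methylprop-2-en-1-yl]oxy}dimethylsilane; 5 [(E)-5-chloro-3-methylpent-3-en-1-yn-1-yl]trimethylsilane
Product: 12 tert-butyl{[(2E,5E)-2,6-dimethyl-8-(trimethylsilyl)octa-2,5-dien-7-yn-1-yl]oxy}dimethylsilane, via alkenyllithium 10 (not isolated), via alkenylzinc chloride 11 (not isolated)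
Conditions: 9, t-BuLi (2.05 equiv), Et2O, −78 °C; ZnCl2 (1.1 equiv), THF, −78 to 0 °C; then 5, Pd(PPh3)4 (5 mol%), THF, 0 °C to rt
Reagents that add atoms: none
Why: In this Negishi alkenyl–allyl cross-coupling, iodine–lithium exchange and transmetalation to zinc proceed with retention, and zerovalent palladium ionises the allylic chloride to a π-allyl complex that should couple at its unsubstituted terminus (C5) faster than it isomerises, so the C5–C6 bond forms with both E alkenes intact.

Step 6
Reactants: 12 tert-butyl{[(2E,5E)-2,6-dimethyl-8-(trimethylsilyl)octa-2,5-dien-7-yn-1-yl]oxy}dimethylsilane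
Product: 13 tert-butyl{[(2E,5E)-2,6-dimethylocta-2,5-dien-7-yn-1-yl]oxy}dimethylsilane
Conditions: K2CO3 (0.3 equiv), MeOH, rt
Reagents that add atoms: none
Why: Base-catalysed methanolysis of the alkynyl C–Si bond (protodesilylation) is much faster than cleavage of a primary tert-butyldimethylsilyl ether, so only the alkyne terminus is freed.

Step 7
Reactants: 13 tert-butyl{[(2E,5E)-2,6-dimethylocta-2,5-dien-7-yn-1-yl]oxy}dimethylsilane
Product: 15 {[(2E,5E,7E)-8-bromo-2,6-dimethylocta-2,5,7-trien-1-yl]oxy}(tert-butyl)dimethylsilane, via alkenylzirconocene chloride 14 (not isolated)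
Conditions: Cp2Zr(H)Cl (1.5 equiv), THF, rt, dark; then NBS (1.5 equiv), 0 °C
Reagents that add atoms: N-bromosuccinimide, O=C1CCC(=O)N1Br
Why: Hydrozirconation adds Zr–H syn to the terminal alkyne with zirconium on the terminal carbon, the trisubstituted alkenes being inert, and bromodezirconation with retention should give the E bromoalkene at C1=C2.

Step 8
Reactants: 15 {[(2E,5E,7E)-8-bromo-2,6-dimethylocta-2,5,7-trien-1-yl]oxy}(tert-butyl)dimethylsilane
Product: 16 (2E,5E,7E)-8-bromo-2,6-dimethylocta-2,5,7-trien-1-ol
Conditions: HF·pyridine, pyridine, THF, 0 °C to rt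
Reagents that add atoms: none
Why: Buffered fluoride-mediated desilylation of a primary silyl ether is mild enough to leave the vinylic bromide and the skipped triene unchanged.

Step 9
Reactants: 16 (2E,5E,7E)-8-bromo-2,6-dimethylocta-2,5,7-trien-1-ol
Product: 17 [(2R,3R)-3-[(2E,4E)-5-bromo-3-methylpenta-2,4-dien-1-yl]-2-methyloxiran-2-yl]methanol
Conditions: Ti(OiPr)4 (10 mol%), D-(−)-diethyl tartrate (12 mol%), t-BuOOH (2 equiv, isooctane), 4 Å molecular sieves, CH2Cl2, −20 °C
Reagents that add atoms: tert-butyl hydroperoxide, CC(C)(C)OO
Why: In the Sharpless asymmetric epoxidation the titanium tartrate complex binds the allylic hydroxyl and delivers oxygen to one face of the E C6=C7 alkene only, D-(−)-tartrate giving the 2R,3R oxirane for E 2-methylalk-2-en-1-ols (C6 R and C7 R), while the bromodiene has no directing group and should stay untouched.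

Step 10
Reactants: 17 [(2R,3R)-3-[(2E,4E)-5-bromo-3-methylpenta-2,4-dien-1-yl]-2-methyloxiran-2-yl]methanol
Product: 18 (2S,3R)-3-[(2E,4E)-5-bromo-3-methylpenta-2,4-dien-1-yl]-2-(chloromethyl)-2-methyloxirane
Conditions: PPh3 (1.5 equiv), CCl4, NaHCO3 (solid), 70 °C
Reagents that add atoms: carbon tetrachloride, ClC(Cl)(Cl)Cl
Why: In this Appel reaction on a 2,3-epoxy alcohol, chloride displaces the alkoxyphosphonium group at the primary carbon while solid NaHCO3 scavenges acid, so the oxirane and both stereocentres should be unchanged (the C7 descriptor becomes S only because CH2Cl now outranks the ring carbon).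

Step 11
Reactants: 18 (2S,3R)-3-[(2E,4E)-5-bromo-3-methylpenta-2,4-dien-1-yl]-2-(chloromethyl)-2-methyloxirane
Product: 20 (2S,3R,5R)-3-bromo-5-[(2R)-2-bromo-1-chloropropan-2-yl]-2-[(E)-2-bromoethenyl]-2-methyloxolane, via bicyclic oxonium ion 19 (not isolated)
Conditions: Br2 (1.0 equiv, dilute solution added slowly), CH2Cl2, −78 °C, dark
Reagents that add atoms: bromine, BrBr
Why: Proposed new method: Br2 should deliver Br+ to C4 of the C3=C4 alkene, the only electron-rich π bond (C1=C2 is deactivated by its bromine) and the one whose charge develops at the tertiary, allylic C3; the oxirane oxygen, tethered through C5–C6, then attacks C3 anti to the bridging bromine to give the 1-oxoniabicyclo[3.1.0]hexane ion 19, and the bromide released in the first event opens 19 at C7 with inversion, so the reagent is consumed completely. The closest known reaction types are the intramolecular bromonium-ion-assisted opening of epoxides, in which an epoxy alkene gives a bicyclic oxonium ion that an external nucleophile such as a halide captures, and the 5-endo halocyclisation of E homoallylic alcohols to 2,5-trans-3-halo-oxolanes; what has not been shown is their union, an oxirane oxygen closing in the endo mode followed by bromide capture at a tertiary carbon that bears a chloromethyl group. The oxolane (O, C3, C4, C5, C6) closes in the 5-endo mode with respect to the bromonium ion, the 4-exo closure at C4 and a seven-membered closure at C1 being far less favourable, while the oxirane (O, C6, C7) is the ring that opens. C6 keeps the configuration from step 9, C7 is set by backside attack of bromide on the oxonium ion (S in 18 becomes R), C3 and C4 are set by anti addition of oxygen and bromine across the E alkene (C3 methyl cis to C4–Br), and the alkene face is chosen by C6 through an envelope transition state that keeps the bromovinyl group on the convex face of the forming bicycle, away from C7 and its inward-pointing methyl. The step needs ring closure to outrun collapse of the bromonium bromide ion pair to the 3,4-dibromide, which slow addition of Br2 at −78 °C should favour by keeping bromide and tribromide scarce, and it needs opening at C7 in preference to C6 (which would give an oxane) and to C3, the first being secured by the tertiary character of C7 and the hindered ring-fusion position of C6 and the second by the oxirane strain that opening at C3 would not release.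

Compound list
1 | (E)-3-methylpent-2-en-4-yn-1-ol | C#C/C(C)=C/CO | starting material
2 | dilithio alkoxide acetylide of 1 (formed in the flask) | [Li]C#C/C(C)=C/CO[Li] | intermediate
3 | trimethyl{[(E)-3-methyl-5-(trimethylsilyl)pent-2-en-4-yn-1-yl]oxy}silane (bis-silyl ether, formed in the flask) | C[Si](C)(C)C#C/C(C)=C/CO[Si](C)(C)C | intermediate
4 | (E)-3-methyl-5-(trimethylsilyl)pent-2-en-4-yn-1-ol | C[Si](C)(C)C#C/C(C)=C/CO | intermediate
5 | [(E)-5-chloro-3-methylpent-3-en-1-yn-1-yl]trimethylsilane | C[Si](C)(C)C#C/C(C)=C/CCl | intermediate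
6 | prop-2-yn-1-ol (propargyl alcohol) | C#CCO | starting material
7 | dimethylaluminium (E)-3-(dimethylalumanyl)-2-methylprop-2-en-1-olate (alkenylalane, formed in the flask) | C[Al](C)OC/C(C)=C/[Al](C)C | intermediate
8 | (E)-3-iodo-2-methylprop-2-en-1-ol | OC/C(C)=C/I | intermediate
9 | tert-butyl{[(E)-3-iodo-2-methylprop-2-en-1-yl]oxy}dimethylsilane | CC(C)(C)[Si](C)(C)OC/C(C)=C/I | intermediate
10 | [(E)-3-{[tert-butyl(dimethyl)silyl]oxy}-2-methylprop-1-en-1-yl]lithium (formed in the flask) | CC(C)(C)[Si](C)(C)OC/C(C)=C/[Li] | intermediate
11 | [(E)-3-{[tert-butyl(dimethyl)silyl]oxy}-2-methylprop-1-en-1-yl]zinc chloride (formed in the flask) | CC(C)(C)[Si](C)(C)OC/C(C)=C/[Zn]Cl | intermediate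
12 | tert-butyl{[(2E,5E)-2,6-dimethyl-8-(trimethylsilyl)octa-2,5-dien-7-yn-1-yl]oxy}dimethylsilane | C[Si](C)(C)C#C/C(C)=C/C/C=C(\C)CO[Si](C)(C)C(C)(C)C | intermediate
13 | tert-butyl{[(2E,5E)-2,6-dimethylocta-2,5-dien-7-yn-1-yl]oxy}dimethylsilane | C#C/C(C)=C/C/C=C(\C)CO[Si](C)(C)C(C)(C)C | intermediate
14 | chlorobis(cyclopentadienyl)[(1E,3E,6E)-8-{[tert-butyl(dimethyl)silyl]oxy}-3,7-dimethylocta-1,3,6-trien-1-yl]zirconium (formed in the flask; cyclopentadienyl rings drawn σ-bonded) | Cl[Zr](/C=C/C(C)=C/C/C=C(\C)CO[Si](C)(C)C(C)(C)C)(C1C=CC=C1)C1C=CC=C1 | intermediate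
15 | {[(2E,5E,7E)-8-bromo-2,6-dimethylocta-2,5,7-trien-1-yl]oxy}(tert-butyl)dimethylsilane | Br/C=C/C(C)=C/C/C=C(\C)CO[Si](C)(C)C(C)(C)C | intermediate
16 | (2E,5E,7E)-8-bromo-2,6-dimethylocta-2,5,7-trien-1-ol | Br/C=C/C(C)=C/C/C=C(\C)CO | intermediate
17 | [(2R,3R)-3-[(2E,4E)-5-bromo-3-methylpenta-2,4-dien-1-yl]-2-methyloxiran-2-yl]methanol | Br/C=C/C(C)=C/C[C@H]1O[C@]1(C)CO | intermediate
18 | (2S,3R)-3-[(2E,4E)-5-bromo-3-methylpenta-2,4-dien-1-yl]-2-(chloromethyl)-2-methyloxirane | Br/C=C/C(C)=C/C[C@H]1O[C@]1(C)CCl | intermediate
19 | 3-bromo-2-[(E)-2-bromoethenyl]-6-(chloromethyl)-2,6-dimethyl-1-oxoniabicyclo[3.1.0]hexane, chain numbering 3S,4R,6R,7S, bromide as counter-ion (formed in the flask) | C[C@@]1(CCl)[C@H]2C[C@@H](Br)[C@](C)(/C=C/Br)[O+]12 | intermediate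
20 | (2S,3R,5R)-3-bromo-5-[(2R)-2-bromo-1-chloropropan-2-yl]-2-[(E)-2-bromoethenyl]-2-methyloxolane | C[C@](Br)(CCl)[C@H]1C[C@@H](Br)[C@](C)(/C=C/Br)O1 | target

Total step count: 11.
Longest linear sequence: 9 steps (from 6 through steps 3 to 11; the sequence from 1 through steps 1, 2 and 5 to 11 is equally long).

Steps most likely to fail

Step 11 (Proposed new method). The bromonium bromide ion pair may collapse to the vicinal 3,4-dibromide before the oxirane oxygen engages. Bromide may also open the oxonium ion at C6 with ring enlargement, or the two alkene faces may be poorly distinguished. The fallback uses known chemistry, sets out from 18 and comes back at 20, and separates the two bond-forming events. Acid-promoted opening of the trisubstituted oxirane by bromide at the more substituted carbon C7 with inversion (anhydrous HBr in Et2O/CH2Cl2, −78 °C) should give (2R,3R,5E,7E)-2,8-dibromo-1-chloro-2,6-dimethylocta-5,7-dien-3-ol F1; the regiochemistry of this opening would have to be confirmed. This E homoallylic alcohol would then be closed by a 5-endo bromoetherification (NBS, MeCN, −40 °C), the established route to 2,5-trans-3-bromo-oxolanes, in which the C6 hydroxyl attacks C3 anti to bromine and the target 20 results.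

Step 5. The π-allylpalladium intermediate is conjugated to the silylalkyne, so the alkenylzinc may attack its substituted terminus or add through the alkyne to give a vinylallene. The intermediate may also equilibrate and erode the E geometry of C3=C4. The fallback sets out from 5 and 6 and comes back at 12, and makes the C5–C6 bond by sp–sp3 alkylation instead of cross-coupling. Copper-mediated coupling of propargyl alcohol 6 with chloride 5 (CuI, NaI, K2CO3, DMF, rt) should give (5E)-6-methyl-8-(trimethylsilyl)oct-5-ene-2,7-diyn-1-ol F2. Hydroxyl-directed, copper-catalysed anti carbomagnesiation of this propargylic alcohol (MeMgCl, CuI 10 mol%, THF, then aq NH4Cl) places the methyl on the carbon next to the carbinol and hydrogen cis to CH2OH. It should thus give (2E,5E)-2,6-dimethyl-8-(trimethylsilyl)octa-2,5-dien-7-yn-1-ol F3, the silylalkyne having no directing group. Silylation (TBSCl, imidazole) then returns to 12.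

Step 10. Displacement at the primary carbon next to the fully substituted oxirane carbon may be slow, which would let chloride or adventitious acid open the oxirane, and heating may degrade the skipped bromotriene. The fallback sets out from 17 and comes back at 18, and separates activation from substitution so that both run cold. Tf2O and 2,6-lutidine in CH2Cl2 at −78 °C should give [(2R,3R)-3-[(2E,4E)-5-bromo-3-methylpenta-2,4-dien-1-yl]-2-methyloxiran-2-yl]methyl trifluoromethanesulfonate F4. This glycidyl-type triflate would be displaced at carbon by Bu4NCl between −78 and 0 °C without touching the oxirane, giving 18.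

Further compounds
F1 | step 11 | (2R,3R,5E,7E)-2,8-dibromo-1-chloro-2,6-dimethylocta-5,7-dien-3-ol | C[C@](Br)(CCl)[C@H](O)C/C=C(C)/C=C/Br
F2 | step 5 | (5E)-6-methyl-8-(trimethylsilyl)oct-5-ene-2,7-diyn-1-ol | C[Si](C)(C)C#C/C(C)=C/CC#CCO
F3 | step 5 | (2E,5E)-2,6-dimethyl-8-(trimethylsilyl)octa-2,5-dien-7-yn-1-ol | C[Si](C)(C)C#C/C(C)=C/C/C=C(\C)CO
F4 | step 10 | [(2R,3R)-3-[(2E,4E)-5-bromo-3-methylpenta-2,4-dien-1-yl]-2-methyloxiran-2-yl]methyl trifluoromethanesulfonate | Br/C=C/C(C)=C/C[C@H]1O[C@]1(C)COS(=O)(=O)C(F)(F)F
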